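**Retrosynthetic overview**
1. Feature: the cyclobutane C1–C4 carries CO2Me (C1), CO2H (C2) and the two methyl groups (C3, C4) on one face and both pyranone rings on the other. Its four stereocentres would form a meso set if the C1 and C2 carboxyls were alike, so C1–C2 is taken from a chiral butenolide whose carbinol carbon (→ C1 ester) and lactone carbonyl (→ C2 acid) already differ.
2. Target ⇒ C2 tert-butyl ester 22 ⇒ (O-methylation, enol lactonisation, oxidation, double aldol) dialdehyde 16 + 2 × dianion of methyl 2-methylacetoacetate; both pyranone rings are closed last and together.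
3. 16 ⇒ tricyclic photoadduct 6: glycol cleavage gives the C1 ester, the lactone carbonyl carbon gives the C2 ester, the ring ketal gives the C3/C4 formyl groups.
4. 6 ⇒ [2+2] across C1–C4 and C2–C3 ⇒ (S)-butenolide 2 + ring-locked tetrasubstituted alkene 5 (from dimethylmaleic anhydride).
5. Ring order: dioxepine (step 3), cyclobutane (step 4), two pyranones (step 15).

Key step: step 4

Remark: locants C1–C4 are those of the target cyclobutane, and "top face" is the face of the C1/C2 carboxyl carbons and the C3/C4 methyl groups. The carbinol and C-methyl centres made in step 13 form as mixtures, are erased in steps 14–15 and are left undefined in the SMILES. Compounds 1, 3 and 17 are taken as purchasable.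

**Route**

Step 1
Reactants: 1 (S)-5-(hydroxymethyl)furan-2(5H)-one
Product: 2 (S)-5-(pivaloyloxymethyl)furan-2(5H)-one
Conditions: PivCl, pyridine, CH2Cl2, 0 °C → rt
Reagents that add atoms: pivaloyl chloride, CC(C)(C)C(Cl)=O
Why: O-acylation of the primary alcohol with a weak base that does not enolise the butenolide, so the C5 stereocentre is untouched.

Step 2
Reactants: 3 dimethylmaleic anhydride
Product: 4 (Z)-2,3-dimethylbut-2-ene-1,4-diol
Conditions: LiAlH4, Et2O, 0 °C → reflux; aq. NaOH work-up
Reagents that add atoms: none
Why: hydride reduction of both anhydride carbonyls to carbinols; the Z geometry is inherited from the ring and the tetrasubstituted alkene is not reduced.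

Step 3
Reactants: 4 (Z)-2,3-dimethylbut-2-ene-1,4-diol
Product: 5 2,2,5,6-tetramethyl-4,7-dihydro-1,3-dioxepine
Conditions: 2,2-dimethoxypropane, PPTS (cat.), CH2Cl2, rt
Reagents that add atoms: 2,2-dimethoxypropane, COC(C)(C)OC
Why: transketalisation closes the seven-membered ketal on the preorganised Z-diol, and the weak acid avoids allylic ionisation.

Step 4
Reactants: 2 (S)-5-(pivaloyloxymethyl)furan-2(5H)-one; 5 2,2,5,6-tetramethyl-4,7-dihydro-1,3-dioxepine
Product: 6 cis-anti-cis tricyclic lactone photoadduct
Conditions: hν (medium-pressure Hg lamp, quartz), Et2O, −20 °C, 5 (8 equiv), Ar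
Reagents that add atoms: none
Why: Excitation of 2 and intersystem crossing give its triplet, which bonds through the β-carbon (future C1) to one alkene carbon of 5 (future C4) to form a triplet 1,4-biradical; after spin inversion the α-radical (future C2) recombines with the tertiary radical (future C3). This is the enone–alkene [2+2] photocycloaddition, known for 5-substituted 2(5H)-furanones with cyclic and tetrasubstituted alkenes, and the cyclobutane is the only ring closed, by 1,4-biradical recombination. C1 and C2 come out cis because the five-membered lactone cannot bridge a trans fusion, and their absolute sense is fixed by the C5 stereocentre of 2, whose pivaloyloxymethyl arm blocks one face so that 5 adds anti to it. C3 and C4 keep the cis relation of their methyl groups because both carbons stay tied in the seven-membered ring throughout the life of the biradical, which should leave only the cis-fused closure open. The step further needs the exo orientation, with the dioxepine ring turned away from the lactone and the methyl groups above it, and the bulk of that ring with its gem-dimethyl ketal against the lactone is what should secure it; regiochemistry is no issue since 5 is symmetric. Direct irradiation in ether avoids acetone, whose triplet would add to the electron-rich alkene (Paterno–Büchi), and excess 5 at low temperature holds back furanone dimerisation.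

Step 5
Reactants: 6 cis-anti-cis tricyclic lactone photoadduct
Product: 7 triol with the ring ketal intact
Conditions: LiAlH4, THF, 0 °C → rt; aq. NaOH work-up
Reagents that add atoms: none
Why: hydride reduction opens the lactone to the C2 carbinol and the secondary alcohol and cleaves the pivalate; no stereocentre is touched and the ketal is inert to hydride.

Step 6
Reactants: 7 triol with the ring ketal intact
Product: 8 bis-ketal alcohol with free C2 hydroxymethyl
Conditions: 2,2-dimethoxypropane (1.5 equiv), PPTS (cat.), CH2Cl2, 0 °C → rt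
Reagents that add atoms: 2,2-dimethoxypropane, COC(C)(C)OC
Why: ketalisation should select the terminal 1,2-diol because the five-membered dioxolane is favoured over any seven-membered alternative, and the weak acid should not open the existing ring ketal at a useful rate.

Step 7
Reactants: 8 bis-ketal alcohol with free C2 hydroxymethyl
Product: 10 bis-ketal C2 carboxylic acid, via C2 aldehyde 9 (not isolated)
Conditions: TEMPO (cat.), NaOCl (cat.), NaClO2, MeCN/NaH2PO4–Na2HPO4 buffer (pH 6.7), 35 °C
Reagents that add atoms: sodium chlorite, [Na+].[O-]Cl=O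
Why: oxoammonium oxidation to the aldehyde and immediate chlorite oxidation to the acid in buffered medium, so the ketals survive and the aldehyde should not live long enough to epimerise at C2.

Step 8
Reactants: 10 bis-ketal C2 carboxylic acid
Product: 11 bis-ketal C2 tert-butyl ester
Conditions: O-tert-butyl-N,N′-diisopropylisourea (4 equiv), CH2Cl2, rt
Reagents that add atoms: O-tert-butyl-N,N′-diisopropylisourea, CC(C)NC(=NC(C)C)OC(C)(C)C
Why: the acid protonates the isourea and the carboxylate captures the tert-butyl cation, so the ester forms at oxygen away from the hindered C2 and without added acid that would harm the ketals.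

Step 9
Reactants: 11 bis-ketal C2 tert-butyl ester
Product: 13 C1 aldehyde C2 tert-butyl ester diol, via tetraol tert-butyl ester 12 (not isolated)
Conditions: H5IO6 (2.5 equiv), EtOAc, 0 °C → rt
Reagents that add atoms: none
Why: periodic acid hydrolyses both isopropylidene ketals and cleaves the freed 1,2-diol as it forms (one-pot acetonide hydrolysis and glycol cleavage); the 1,4-diol is inert to periodate, the γ-hydroxy ester should not accumulate, and C1 is not exposed to base.

Step 10
Reactants: 13 C1 aldehyde C2 tert-butyl ester diol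
Product: 14 C1 carboxylic acid C2 tert-butyl ester diol
Conditions: NaClO2, NaH2PO4, 2-methyl-2-butene, tBuOH/H2O, 0 °C → rt
Reagents that add atoms: sodium chlorite, [Na+].[O-]Cl=O
Why: Pinnick oxidation of the aldehyde at mildly acidic pH, which leaves the free primary alcohols alone and does not epimerise C1.

Step 11
Reactants: 14 C1 carboxylic acid C2 tert-butyl ester diol
Product: 15 C1 methyl ester C2 tert-butyl ester diol
Conditions: TMSCHN2, toluene/MeOH (4:1), 0 °C
Reagents that add atoms: (trimethylsilyl)diazomethane, C[Si](C)(C)C=[N+]=[N-]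
Why: methylation of the acid by the diazoalkane under neutral conditions; the hydroxymethyl groups on the opposite face cannot lactonise onto either ester because that would need a trans-fused five-membered ring.

Step 12
Reactants: 15 C1 methyl ester C2 tert-butyl ester diol
Product: 16 C3/C4 dialdehyde
Conditions: (COCl)2, DMSO, CH2Cl2, −78 °C; Et3N, −78 → 0 °C
Reagents that add atoms: none
Why: Swern oxidation turns both carbinols into alkoxysulfonium ions before any aldehyde exists, which avoids the lactol-to-lactone path of cis-1,4-diols; both aldehydes sit on quaternary carbons and cannot enolise.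

Step 13
Reactants: 16 C3/C4 dialdehyde; 17 methyl 2-methylacetoacetate
Product: 19 bis(δ-hydroxy-β-keto ester), via dilithium dianion 18 (not isolated)
Conditions: 17 (5 equiv), LiN(iPr)2 (10.5 equiv), THF, −78 → 0 °C; then 16, −78 °C; sat. NH4Cl
Reagents that add atoms: none
Why: γ-selective aldol addition of the β-keto ester dianion to both aldehydes, which at −78 °C should be much faster than attack on or deprotonation next to the C1/C2 esters; the new centres are mixtures of no consequence.

Step 14
Reactants: 19 bis(δ-hydroxy-β-keto ester)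
Product: 20 bis(β,δ-diketo ester)
Conditions: Dess–Martin periodinane (3 equiv), CH2Cl2, 0 °C → rt
Reagents that add atoms: none
Why: Dess–Martin oxidation of both secondary carbinols to ketones under near-neutral conditions that spare both esters.

Step 15
Reactants: 20 bis(β,δ-diketo ester)
Product: 21 bis(4-hydroxy-3-methyl-2-pyranone)
Conditions: DBU, toluene, rt → 60 °C; dilute HCl work-up
Reagents that add atoms: none
Why: base-mediated enol lactonisation, in which the enol oxygen of each ring-side ketone attacks its methyl ester with loss of methanol and tautomerisation gives the 4-hydroxy-2-pyranone; DBU is too weak to epimerise C1 or C2.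

Step 16
Reactants: 21 bis(4-hydroxy-3-methyl-2-pyranone)
Product: 22 bis(4-methoxy-3-methyl-2-pyranone) C2 tert-butyl ester
Conditions: Me2SO4, K2CO3, acetone, rt → 50 °C
Reagents that add atoms: dimethyl sulfate, COS(=O)(=O)OC
Why: O-alkylation of the vinylogous acid, which under carbonate and dimethyl sulfate should go mainly at the C4 oxygen to the 4-methoxy-2-pyranone and not to the 2-methoxy-4-pyranone.

Step 17
Reactants: 22 bis(4-methoxy-3-methyl-2-pyranone) C2 tert-butyl ester
Product: 23 CNP0481603.1
Conditions: TFA/CH2Cl2 (1:4), 0 °C → rt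
Reagents that add atoms: none
Why: acidolysis of the tert-butyl ester by loss of the tert-butyl cation; the methyl ester and the methoxypyranones are stable to the acid and no base touches C1 or C2.

**Compound list**

1 | (S)-5-(hydroxymethyl)furan-2(5H)-one | O1[C@H](CO)C=CC1=O | starting material
2 | (S)-5-(pivaloyloxymethyl)furan-2(5H)-one | O1[C@H](COC(=O)C(C)(C)C)C=CC1=O | intermediate
3 | dimethylmaleic anhydride (3,4-dimethylfuran-2,5-dione) | CC1=C(C)C(=O)OC1=O | starting material
4 | (Z)-2,3-dimethylbut-2-ene-1,4-diol | C/C(CO)=C(\C)CO | intermediate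
5 | 2,2,5,6-tetramethyl-4,7-dihydro-1,3-dioxepine | CC1=C(C)COC(C)(C)OC1 | intermediate
6 | cis-anti-cis photoadduct: cyclobutane fused at C1–C2 to a γ-lactone [C2–C(=O)–O–CH(CH2OPiv)–C1, carbinol carbon (S), CH2OPiv anti to the four-membered ring] and at C3–C4 to a 2,2-dimethyl-1,3-dioxepane; lactone and C3/C4 methyl groups on the top face, dioxepane on the bottom face | O2[C@H](COC(=O)C(C)(C)C)[C@@H]1[C@H](C2=O)[C@@](C)(C3)[C@@]1(C)COC(C)(C)O3 | intermediate
7 | triol: (S)-1,2-dihydroxyethyl on C1 and hydroxymethyl on C2 (top face), methyl on C3 and C4 (top face), C3/C4 CH2O arms tied as the 2,2-dimethyl-1,3-dioxepane (bottom face) | O[C@H](CO)[C@@H]1[C@H](CO)[C@@](C)(C2)[C@@]1(C)COC(C)(C)O2 | intermediate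
8 | bis-ketal alcohol: as 7 with the glycol closed to the (S)-2,2-dimethyl-1,3-dioxolan-4-yl group on C1 and the C2 hydroxymethyl free | O3[C@H](COC3(C)C)[C@@H]1[C@H](CO)[C@@](C)(C2)[C@@]1(C)COC(C)(C)O2 | intermediate
9 | C2 aldehyde corresponding to 8 | O3[C@H](COC3(C)C)[C@@H]1[C@H](C=O)[C@@](C)(C2)[C@@]1(C)COC(C)(C)O2 | intermediate
10 | C2 carboxylic acid corresponding to 8 | O3[C@H](COC3(C)C)[C@@H]1[C@H](C(=O)O)[C@@](C)(C2)[C@@]1(C)COC(C)(C)O2 | intermediate
11 | tert-butyl ester of 10 | O3[C@H](COC3(C)C)[C@@H]1[C@H](C(=O)OC(C)(C)C)[C@@](C)(C2)[C@@]1(C)COC(C)(C)O2 | intermediate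
12 | tetraol: C2 tert-butyl ester, (S)-1,2-dihydroxyethyl on C1, hydroxymethyl on C3 and C4 (bottom face) | O[C@H](CO)[C@@H]1[C@H](C(=O)OC(C)(C)C)[C@@](C)(CO)[C@@]1(C)CO | intermediate
13 | C1 formyl, C2 tert-butyl ester, C3/C4 bis(hydroxymethyl) cyclobutane | O=C[C@@H]1[C@H](C(=O)OC(C)(C)C)[C@@](C)(CO)[C@@]1(C)CO | intermediate
14 | C1 carboxylic acid, C2 tert-butyl ester, C3/C4 bis(hydroxymethyl) cyclobutane | OC(=O)[C@@H]1[C@H](C(=O)OC(C)(C)C)[C@@](C)(CO)[C@@]1(C)CO | intermediate
15 | C1 methyl ester, C2 tert-butyl ester, C3/C4 bis(hydroxymethyl) cyclobutane | COC(=O)[C@@H]1[C@H](C(=O)OC(C)(C)C)[C@@](C)(CO)[C@@]1(C)CO | intermediate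
16 | C1 methyl ester, C2 tert-butyl ester, C3/C4 diformyl cyclobutane | COC(=O)[C@@H]1[C@H](C(=O)OC(C)(C)C)[C@@](C)(C=O)[C@@]1(C)C=O | intermediate
17 | methyl 2-methylacetoacetate (methyl 2-methyl-3-oxobutanoate) | COC(=O)C(C)C(C)=O | starting material
18 | dilithium dianion of 17 (C2 and C4 deprotonated) | [Li+].[Li+].[CH2-]C(=O)[C-](C)C(=O)OC | intermediate
19 | bis(δ-hydroxy-β-keto ester): C3 and C4 each carry CH(OH)CH2C(=O)CH(CH3)CO2CH3 | COC(=O)[C@@H]1[C@H](C(=O)OC(C)(C)C)[C@@](C)(C(O)CC(=O)C(C)C(=O)OC)[C@@]1(C)C(O)CC(=O)C(C)C(=O)OC | intermediate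
20 | bis(β,δ-diketo ester): C3 and C4 each carry C(=O)CH2C(=O)CH(CH3)CO2CH3 | COC(=O)[C@@H]1[C@H](C(=O)OC(C)(C)C)[C@@](C)(C(=O)CC(=O)C(C)C(=O)OC)[C@@]1(C)C(=O)CC(=O)C(C)C(=O)OC | intermediate
21 | C3/C4 bis(4-hydroxy-3-methyl-2-oxo-2H-pyran-6-yl) C1 methyl C2 tert-butyl diester | COC(=O)[C@@H]1[C@H](C(=O)OC(C)(C)C)[C@@](C)(c2cc(O)c(C)c(=O)o2)[C@@]1(C)c1cc(O)c(C)c(=O)o1 | intermediate
22 | C3/C4 bis(4-methoxy-3-methyl-2-oxo-2H-pyran-6-yl) C1 methyl C2 tert-butyl diester | COC(=O)[C@@H]1[C@H](C(=O)OC(C)(C)C)[C@@](C)(c2cc(OC)c(C)c(=O)o2)[C@@]1(C)c1cc(OC)c(C)c(=O)o1 | intermediate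
23 | CNP0481603.1: cyclobutane with CO2CH3 on C1, CO2H on C2, and methyl plus 4-methoxy-3-methyl-2-oxo-2H-pyran-6-yl on each of C3 and C4; (1R,2S,3R,4S) in these locants; both carboxyl groups and both methyl groups on one face | COC(=O)[C@@H]1[C@H](C(=O)O)[C@@](C)(c2cc(OC)c(C)c(=O)o2)[C@@]1(C)c1cc(OC)c(C)c(=O)o1 | target

**Totals**
Total step count: 17. Longest linear sequence: 16 steps (3 → 23 through steps 2–17); the butenolide branch is 15 steps.

**Steps most likely to fail**

Step 4. The alkene may add without enough discrimination between the two faces of the butenolide, which erodes the absolute sense, or hydrogen transfer inside the biradical may outrun ring closure. The fallback sets out from 5 and comes back at 15; it takes the stereocentre out of the photochemical step. Maleic anhydride and 5 are irradiated with acetophenone as sensitiser (MeCN, Pyrex, 0 °C) to the meso cis-anti-cis cyclobutane anhydride F1. Methanolysis mediated by quinidine or quinine (MeOH, toluene, −55 °C), a known desymmetrisation of meso cyclic anhydrides, should open one of the two enantiotopic carbonyl groups to the hemiester F2. The two alkaloids are pseudoenantiomeric, and the one that places the methyl ester on C1 is to be chosen by correlation with 15. O-tert-Butyl-N,N′-diisopropylisourea then gives the mixed diester F3, and PPTS in MeOH removes the ring ketal to give 15.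

Step 13. After the first addition the lithium alkoxide may close onto the neighbouring formyl group, and the lactolate may resist the second addition; retro-aldol on warming is the other loss. The fallback sets out from 17 (used with 16) and comes back at 19; it replaces the anionic aldol by a Lewis-acid aldol. 17 is silylated (Me3SiCl, Et3N) to the silyl enol ether F4 and then (LiN(iPr)2, Me3SiCl, THF, −78 °C) to the bis(silyloxy)diene F5. A vinylogous Mukaiyama aldol of F5 (3 equiv) with 16 (BF3·OEt2, CH2Cl2, −78 °C, aqueous work-up) should give 19 with no free alkoxide on the way.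

Step 9. In the acidic medium the freed secondary hydroxyl may close onto the C2 tert-butyl ester before periodate cleaves the glycol, or the seven-membered ketal may be hydrolysed incompletely. The fallback sets out from 6 and comes back at 13; it keeps C2 at the acid level throughout and masks the glycol as silyl ethers that fluoride removes. 6 is saponified (KOH, MeOH/H2O) to the potassium carboxylate F6. Silylation (tBuMe2SiCl, imidazole, DMF) gives the tris-silyl compound F7, whose silyl ester is hydrolysed selectively (K2CO3, MeOH/THF/H2O) to the acid F8. The isourea of step 8 gives the tert-butyl ester F9, and buffered fluoride (Bu4NF/AcOH, THF) frees the glycol F10 under neutral conditions. NaIO4 (THF/pH 7 buffer) cleaves it to the aldehyde F11, and only then does aqueous AcOH remove the ring ketal to give 13.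

**Further compounds**

F1 | step 4 | meso cis-anti-cis cyclobutane-1,2-dicarboxylic anhydride with the C3/C4 methyl groups syn and the 2,2-dimethyl-1,3-dioxepane anti to the anhydride | O3C(=O)[C@@H]1[C@H](C3=O)[C@@](C)(C2)[C@@]1(C)COC(C)(C)O2
F2 | step 4 | hemiester: C1 methyl ester, C2 carboxylic acid, ring ketal intact | COC(=O)[C@@H]1[C@H](C(=O)O)[C@@](C)(C2)[C@@]1(C)COC(C)(C)O2
F3 | step 4 | C1 methyl C2 tert-butyl diester, ring ketal intact | COC(=O)[C@@H]1[C@H](C(=O)OC(C)(C)C)[C@@](C)(C2)[C@@]1(C)COC(C)(C)O2
F4 | step 13 | methyl 2-methyl-3-(trimethylsilyloxy)but-2-enoate | COC(=O)C(C)=C(C)O[Si](C)(C)C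
F5 | step 13 | 1-methoxy-2-methyl-1,3-bis(trimethylsilyloxy)buta-1,3-diene | COC(O[Si](C)(C)C)=C(C)C(=C)O[Si](C)(C)C
F6 | step 9 | potassium C2 carboxylate with (S)-1,2-dihydroxyethyl on C1, ring ketal intact | O[C@H](CO)[C@@H]1[C@H](C(=O)[O-])[C@@](C)(C2)[C@@]1(C)COC(C)(C)O2.[K+]
F7 | step 9 | tris(tert-butyldimethylsilyl) compound: silyl ester on C2, bis-silyl ether of the glycol | CC(C)(C)[Si](C)(C)O[C@H](CO[Si](C)(C)C(C)(C)C)[C@@H]1[C@H](C(=O)O[Si](C)(C)C(C)(C)C)[C@@](C)(C2)[C@@]1(C)COC(C)(C)O2
F8 | step 9 | C2 carboxylic acid with bis-silylated glycol | CC(C)(C)[Si](C)(C)O[C@H](CO[Si](C)(C)C(C)(C)C)[C@@H]1[C@H](C(=O)O)[C@@](C)(C2)[C@@]1(C)COC(C)(C)O2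
F9 | step 9 | C2 tert-butyl ester with bis-silylated glycol | CC(C)(C)[Si](C)(C)O[C@H](CO[Si](C)(C)C(C)(C)C)[C@@H]1[C@H](C(=O)OC(C)(C)C)[C@@](C)(C2)[C@@]1(C)COC(C)(C)O2
F10 | step 9 | C2 tert-butyl ester with free (S)-glycol on C1, ring ketal intact | O[C@H](CO)[C@@H]1[C@H](C(=O)OC(C)(C)C)[C@@](C)(C2)[C@@]1(C)COC(C)(C)O2
F11 | step 9 | C1 formyl C2 tert-butyl ester, ring ketal intact | O=C[C@@H]1[C@H](C(=O)OC(C)(C)C)[C@@](C)(C2)[C@@]1(C)COC(C)(C)O2
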